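The only ring alkene, C6=C7 in ring B, is treated as the trace of a C6 silyl enol ether. Ring B is therefore cut at C5–C10 and C8–C9, giving a C5=C6–C7=C8 silyloxydiene and a C9=C10 (E)-enal linked through C1–C4. One catalyst-controlled intramolecular [4+2] cycloaddition closes rings A and B and sets quaternary C10. C5, C8 and C9 sit next to carbonyl groups and are settled afterwards by equilibration to the trans-fused decalin with C8 and C9 substituents both equatorial. The precursor is an acyclic (2E,4Z,10E)-trienal with a 4-silyloxydienoate at one end and a β-methyl enal at the other.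

Key step: step 8

Remarks and assumptions on the chemistry
- Atom labels follow labdane numbering: C1–C10 decalin (C18/C19 on C4, C20 on C10), C11–C16 side chain on C9, C17 the carboxyl carbon on C8.
- The dienol ether is carried as the triisopropylsilyl rather than the tert-butyldimethylsilyl ether. That group has the best record with triflimide-activated oxazaborolidines and survives the release and oxidation of the C11 alcohol; the bonds formed are unchanged.
- The chain is built by carboalumination of 5-chloropent-1-yne instead of by degradation of a terpene alcohol, which shortens the approach to the trienal.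
- An endo cycloaddition of an (E,E)-diene with an (E)-enal must place C11, C17 and C20 on one face. Adduct 17 is therefore the C8 epimer of the target array (8R in 17), and step 10 inverts C8.
- Assumption: the (S)-catalyst is chosen from the formyl C–H···O binding model, which is established for α-substituted acroleins but not for β,β-disubstituted enals. If the first adduct proves antipodal, the (R)-catalyst from (R)-diphenylprolinol is used with no other change.

Step 1
Reactants: 1 5-chloropent-1-yne
Product: 4 (E)-6-chloro-3-methylhex-2-en-1-ol, via alkenylalane 2 (not isolated), via lithium alanate 3 (not isolated)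
Conditions: AlMe3, Cp2ZrCl2 (20 mol %), CH2Cl2, 0 °C to rt; then n-BuLi, THF, −78 °C; (CH2O)n, −78 °C to rt; aq. HCl work-up
Reagents that add atoms: trimethylaluminium C[Al](C)C; formaldehyde (as paraformaldehyde) C=O
Why: Zirconium-catalysed syn-carboalumination (Negishi carboalumination) puts methyl on the internal and aluminium on the terminal alkyne carbon, and the derived alanate adds to formaldehyde with retention, which fixes the (E)-trisubstituted alkene; the primary chloride is inert to AlMe3.

Step 2
Reactants: 4 (E)-6-chloro-3-methylhex-2-en-1-ol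
Product: 5 (E)-[(6-chloro-3-methylhex-2-en-1-yl)oxy]triethylsilane
Conditions: Et3SiCl, imidazole, CH2Cl2, 0 °C
Reagents that add atoms: chlorotriethylsilane CC[Si](Cl)(CC)CC
Why: Standard silylation of a primary alcohol; the triethylsilyl ether survives Grignard formation and is cleaved in the acidic work-up of the next step, so no separate deprotection is needed.

Step 3
Reactants: 5 (E)-[(6-chloro-3-methylhex-2-en-1-yl)oxy]triethylsilane; 6 mesityl oxide (4-methylpent-3-en-2-one)
Product: 9 (E)-10-hydroxy-4,4,8-trimethyldec-8-en-2-one, via Grignard reagent 7 (not isolated), via trimethylsilyl enol ether 8 (not isolated)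
Conditions: Mg, THF, reflux; then 6, CuBr·SMe2 (5 mol %), Me3SiCl, DMPU, THF, −78 °C; then AcOH/THF/H2O, rt
Reagents that add atoms: none
Why: Magnesium insertion into the primary chloride and chlorosilane-accelerated, copper-catalysed 1,4-addition of the Grignard reagent to the β,β-disubstituted enone build quaternary C4 (conjugate addition), and mild aqueous acid hydrolyses both the silyl enol ether and the triethylsilyl ether.

Step 4
Reactants: 9 (E)-10-hydroxy-4,4,8-trimethyldec-8-en-2-one; 10 glyoxylic acid (used as the monohydrate)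
Product: 11 (2E,10E)-12-hydroxy-6,6,10-trimethyl-4-oxododeca-2,10-dienoic acid
Conditions: pyrrolidine, AcOH, MeOH, 60 °C
Reagents that add atoms: none
Why: The amine-mediated aldol condensation occurs at the methyl group because the other α-position is a neopentyl methylene, and dehydration gives the conjugated (E)-4-oxo-2-enoic acid as the thermodynamic alkene (C7=C8 with C17 in place).

Step 5
Reactants: 11 (2E,10E)-12-hydroxy-6,6,10-trimethyl-4-oxododeca-2,10-dienoic acid
Product: 12 tert-butyl (2E,10E)-12-hydroxy-6,6,10-trimethyl-4-oxododeca-2,10-dienoate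
Conditions: Me2NCH(Ot-Bu)2, toluene, 80 °C
Reagents that add atoms: N,N-dimethylformamide di-tert-butyl acetal CN(C)C(OC(C)(C)C)OC(C)(C)C
Why: The formamide acetal transfers a tert-butyl group to the carboxylate under neutral conditions (O-alkylation of a carboxylic acid), leaving the allylic alcohol and the 4-oxo-enoate untouched.

Step 6
Reactants: 12 tert-butyl (2E,10E)-12-hydroxy-6,6,10-trimethyl-4-oxododeca-2,10-dienoate
Product: 15 tert-butyl (2E,4Z,10E)-12-hydroxy-6,6,10-trimethyl-4-[(triisopropylsilyl)oxy]dodeca-2,4,10-trienoate, via trimethylsilyl ether 13 (not isolated), via bis-silyl compound 14 (not isolated)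
Conditions: Me3SiCl, Et3N, CH2Cl2, 0 °C; then i-Pr3SiOTf, Et3N, −78 to 0 °C; then K2CO3, MeOH, 0 °C
Reagents that add atoms: triisopropylsilyl trifluoromethanesulfonate CC(C)[Si](OS(=O)(=O)C(F)(F)F)(C(C)C)C(C)C
Why: Soft enolisation of the ketone with a silyl triflate and Et3N can occur only at C5, the bulky CMe2 group taking the position trans to the vinyl substituent and so giving the (4Z)-enol ether, while the alcohol is masked as a trimethylsilyl ether that brief basic methanolysis removes without touching the far more robust triisopropylsilyl enol ether.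

Step 7
Reactants: 15 tert-butyl (2E,4Z,10E)-12-hydroxy-6,6,10-trimethyl-4-[(triisopropylsilyl)oxy]dodeca-2,4,10-trienoate
Product: 16 tert-butyl (2E,4Z,10E)-6,6,10-trimethyl-12-oxo-4-[(triisopropylsilyl)oxy]dodeca-2,4,10-trienoate
Conditions: MnO2, CH2Cl2, rt
Reagents that add atoms: none
Why: MnO2 oxidises only the allylic alcohol (neutral, heterogeneous allylic oxidation), keeps the (E)-geometry and leaves the silyl dienol ether intact.

Step 8
Reactants: 16 tert-butyl (2E,4Z,10E)-6,6,10-trimethyl-12-oxo-4-[(triisopropylsilyl)oxy]dodeca-2,4,10-trienoate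
Product: 17 tert-butyl (1R,2R,4aR,8aR)-1-formyl-5,5,8a-trimethyl-4-[(triisopropylsilyl)oxy]-1,2,4a,5,6,7,8,8a-octahydronaphthalene-2-carboxylate (labdane numbering 5R,8R,9R,10R: trans-fused; C11 formyl, C17 ester and C20 methyl on one face, H5 on the other)
Conditions: (S)-3,3-diphenyl-1-(2-methylphenyl)tetrahydro-1H,3H-pyrrolo[1,2-c][1,3,2]oxazaborole (20 mol %), HN(SO2CF3)2 (17 mol %), CH2Cl2 (0.02 M), −78 to −40 °C; Et3N quench
Reagents that add atoms: none
Why: Proposed new method: the protonated oxazaborolidine binds the formyl oxygen of the s-trans enal (boron syn to the formyl hydrogen, formyl C–H···O contact to the ring oxygen) and lowers its LUMO, so that the nucleophilic enol-ether terminus C5 attacks C10 and C9 closes onto C8 in a concerted but highly asynchronous [4+2] event whose stepwise limit is a Mukaiyama–Michael addition followed by a Michael ring closure. The closest known reactions are Lewis-acid-promoted intramolecular Diels–Alder reactions of 2-silyloxydiene trienals and oxazaborolidinium-catalysed enantioselective Diels–Alder reactions of enals with 2-silyloxydienes; new here is their union on a β,β-disubstituted enal that must create a quaternary carbon next to C4. Ring A closes 6-exo-trig (C5 onto C10 through the four-carbon tether C1–C4, as in the cycloaddition of a 1,7,9-decatriene) and ring B closes 6-endo-trig (C9 onto C8), both as six-membered rings. C10 is set by the catalyst, whose aryl group shields one enal face so that C5 adds to the Si face of C10; C9 follows from the (E)-enal (C11 cis to C20), C5 from the (4Z)-enol ether in the endo-formyl transition state (trans ring fusion), and C8 from the (2E)-enoate in that same transition state (ester cis to C11, the one centre to be inverted later). Only face selectivity at C10 is indispensable, since C5, C8 and C9 each lie α to a carbonyl group in 17 or in the derived 6-ketone and are corrected thermodynamically; polarity matching (donor C5 against acceptor C10, enolate carbon C9 against enone carbon C8) secures the regiochemistry, the geminal methyl groups on C4 bias the tether toward the coiled reactive conformation, and a slight excess of oxazaborolidine over HN(SO2CF3)2 keeps free acid away from the enol ether and the tert-butyl ester.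

Step 9
Reactants: 17 tert-butyl (1R,2R,4aR,8aR)-1-formyl-5,5,8a-trimethyl-4-[(triisopropylsilyl)oxy]-1,2,4a,5,6,7,8,8a-octahydronaphthalene-2-carboxylate
Product: 18 tert-butyl (1R,2S,4aR,8aS)-1-ethenyl-5,5,8a-trimethyl-4-[(triisopropylsilyl)oxy]-1,2,4a,5,6,7,8,8a-octahydronaphthalene-2-carboxylate (same spatial arrangement as 17; descriptors change only through priorities)
Conditions: Ph3PCH3Br, KN(SiMe3)2, THF, 0 °C; then 17, −78 to 0 °C
Reagents that add atoms: methyltriphenylphosphonium bromide C[P+](c1ccccc1)(c1ccccc1)c1ccccc1.[Br-]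
Why: Wittig methylenation of the aldehyde with the non-stabilised ylide turns C11 into the C11=C12 vinyl group and thereby removes the acidifying group at C9 before any strong base is used; the silyl enol ether and the tert-butyl ester do not react.

Step 10
Reactants: 18 tert-butyl (1R,2S,4aR,8aS)-1-ethenyl-5,5,8a-trimethyl-4-[(triisopropylsilyl)oxy]-1,2,4a,5,6,7,8,8a-octahydronaphthalene-2-carboxylate
Product: 20 tert-butyl (1R,2S,4aR,8aS)-1-ethenyl-5,5,8a-trimethyl-4-oxodecahydronaphthalene-2-carboxylate (C8 ester now equatorial, trans to the C9 vinyl group and to C20), via C8-epimeric ketone 19 (not isolated)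
Conditions: Bu4NF, THF, 0 °C; then t-BuOK (0.3 equiv), t-BuOH, rt, under argon
Reagents that add atoms: none
Why: Fluoride cleaves the enol silyl ether to the C6 ketone, and catalytic tert-butoxide then equilibrates C8 (α to the ester) and C5 (α to the ketone) through their enolates to the trans-decalin with the C8 ester equatorial (thermodynamic epimerisation driven by loss of the 1,3-diaxial contact with the C10 methyl group); no alkene can move into conjugation and no retro-Michael opening is possible once C9 carries a vinyl group.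

Step 11
Reactants: 20 tert-butyl (1R,2S,4aR,8aS)-1-ethenyl-5,5,8a-trimethyl-4-oxodecahydronaphthalene-2-carboxylate
Product: 22 tert-butyl (1R,2R,4aR,8aS)-1-ethenyl-5,5,8a-trimethyl-4-{[(trifluoromethyl)sulfonyl]oxy}-1,2,4a,5,6,7,8,8a-octahydronaphthalene-2-carboxylate, via potassium enolate 21 (not isolated)
Conditions: KN(SiMe3)2 (0.98 equiv), THF, −78 °C; PhNTf2, −78 to 0 °C
Reagents that add atoms: N-phenylbis(trifluoromethanesulfonimide) O=S(=O)(N(c1ccccc1)S(=O)(=O)C(F)(F)F)C(F)(F)F
Why: Kinetic deprotonation at the C7 methylene (C5 is a hindered methine between two quaternary carbons) and O-sulfonylation with PhNTf2 give the C6=C7 enol triflate (regioselective enol triflate formation), the slight deficit of base protecting the now allylic C8–H.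

Step 12
Reactants: 22 tert-butyl (1R,2R,4aR,8aS)-1-ethenyl-5,5,8a-trimethyl-4-{[(trifluoromethyl)sulfonyl]oxy}-1,2,4a,5,6,7,8,8a-octahydronaphthalene-2-carboxylate
Product: 23 tert-butyl (1R,2S,4aR,8aS)-1-ethenyl-5,5,8a-trimethyl-1,2,4a,5,6,7,8,8a-octahydronaphthalene-2-carboxylate
Conditions: Pd(OAc)2 (5 mol %), PPh3, HCO2H, n-Bu3N, DMF, 60 °C
Reagents that add atoms: none
Why: Palladium-catalysed formate reduction of the enol triflate (oxidative addition, formate exchange, decarboxylation, C–H reductive elimination) leaves the C6=C7 alkene of the target without affecting the vinyl group or C8.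

Step 13
Reactants: 24 2-(prop-2-yn-1-yloxy)tetrahydro-2H-pyran (commercial THP ether of propargyl alcohol, racemic)
Product: 27 tert-butyl 4-hydroxybut-2-ynoate, via lithium acetylide 25 (not isolated), via THP-protected ynoate 26 (not isolated)
Conditions: n-BuLi, THF, −78 °C; Boc2O, −78 °C; AcOH; then TsOH·H2O (cat.), MeOH, rt
Reagents that add atoms: di-tert-butyl dicarbonate CC(C)(C)OC(=O)OC(=O)OC(C)(C)C
Why: Deprotonation of the terminal alkyne and C-acylation with Boc2O give the tert-butyl ynoate, and acid-catalysed transacetalisation with methanol frees the alcohol while the tert-butyl ester tolerates catalytic TsOH.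

Step 14
Reactants: 27 tert-butyl 4-hydroxybut-2-ynoate
Product: 28 tert-butyl (2Z)-4-hydroxy-3-iodobut-2-enoate
Conditions: NaI, AcOH, 70 °C
Reagents that add atoms: sodium iodide [Na+].[I-]
Why: Conjugate hydroiodination of the ynoate proceeds by anti addition (iodide at C13, proton at C14 from the opposite side), which gives the (Z)-iodoenoate with iodine cis to the ester and the hydroxymethyl group trans to it.

Step 15
Reactants: 28 tert-butyl (2Z)-4-hydroxy-3-iodobut-2-enoate
Product: 29 tert-butyl (2Z)-4-acetoxy-3-iodobut-2-enoate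
Conditions: Ac2O, pyridine, DMAP (cat.), CH2Cl2, 0 °C
Reagents that add atoms: acetic anhydride CC(=O)OC(C)=O
Why: Routine DMAP-catalysed acetylation of a primary allylic alcohol.

Step 16
Reactants: 23 tert-butyl (1R,2S,4aR,8aS)-1-ethenyl-5,5,8a-trimethyl-1,2,4a,5,6,7,8,8a-octahydronaphthalene-2-carboxylate; 29 tert-butyl (2Z)-4-acetoxy-3-iodobut-2-enoate
Product: 31 tert-butyl (1R,2S,4aR,8aS)-1-[(3E)-3-(acetoxymethyl)-5-tert-butoxy-5-oxopent-3-en-1-yl]-5,5,8a-trimethyl-1,2,4a,5,6,7,8,8a-octahydronaphthalene-2-carboxylate, via B-alkyl-9-BBN 30 (not isolated)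
Conditions: 9-BBN, THF, 0 °C to rt; then 29, PdCl2(dppf) (5 mol %), AsPh3, aq. K3PO4, DMF, rt
Reagents that add atoms: none
Why: 9-BBN hydroborates only the monosubstituted C11=C12 alkene, at the terminal carbon, and B-alkyl Suzuki–Miyaura coupling with the alkenyl iodide proceeds with retention of alkene geometry, so the C12 chain ends up cis to the C15 ester as the (13E)-enoate.

Step 17
Reactants: 31 tert-butyl (1R,2S,4aR,8aS)-1-[(3E)-3-(acetoxymethyl)-5-tert-butoxy-5-oxopent-3-en-1-yl]-5,5,8a-trimethyl-1,2,4a,5,6,7,8,8a-octahydronaphthalene-2-carboxylate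
Product: 32 (1R,2S,4aR,8aS)-1-[(3E)-3-(acetoxymethyl)-4-carboxybut-3-en-1-yl]-5,5,8a-trimethyl-1,2,4a,5,6,7,8,8a-octahydronaphthalene-2-carboxylic acid (CNP0108723.1; labdane numbering 5R,8S,9R,10S,13E)
Conditions: CF3CO2H/CH2Cl2 (1:4), 0 °C to rt
Reagents that add atoms: none
Why: Acidolysis removes both tert-butyl esters as isobutene (E1 cleavage), whereas the acetate, the β,γ-unsaturated C8 centre and both alkenes are stable to CF3CO2H at or below room temperature.

Compound list
1 | 5-chloropent-1-yne | C#CCCCCl | starting material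
2 | (E)-(5-chloro-2-methylpent-1-en-1-yl)dimethylalane | C[Al](C)/C=C(\C)CCCCl | intermediate (not isolated)
3 | lithium butyl[(E)-5-chloro-2-methylpent-1-en-1-yl]dimethylalanate | [Li+].CCCC[Al-](C)(C)/C=C(\C)CCCCl | intermediate (not isolated)
4 | (E)-6-chloro-3-methylhex-2-en-1-ol | OC/C=C(\C)CCCCl | intermediate
5 | (E)-[(6-chloro-3-methylhex-2-en-1-yl)oxy]triethylsilane | CC[Si](CC)(CC)OC/C=C(\C)CCCCl | intermediate
6 | mesityl oxide (4-methylpent-3-en-2-one) | CC(=O)C=C(C)C | starting material
7 | (E)-{4-methyl-6-[(triethylsilyl)oxy]hex-4-en-1-yl}magnesium chloride | CC[Si](CC)(CC)OC/C=C(\C)CCC[Mg]Cl | intermediate (not isolated)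
8 | (8E)-4,4,8-trimethyl-10-[(triethylsilyl)oxy]-2-[(trimethylsilyl)oxy]deca-2,8-diene (enol ether geometry not defined) | CC[Si](CC)(CC)OC/C=C(\C)CCCC(C)(C)C=C(C)O[Si](C)(C)C | intermediate (not isolated)
9 | (E)-10-hydroxy-4,4,8-trimethyldec-8-en-2-one | OC/C=C(\C)CCCC(C)(C)CC(C)=O | intermediate
10 | glyoxylic acid (used as the monohydrate) | O=CC(=O)O | starting material
11 | (2E,10E)-12-hydroxy-6,6,10-trimethyl-4-oxododeca-2,10-dienoic acid | OC/C=C(\C)CCCC(C)(C)CC(=O)/C=C/C(=O)O | intermediate
12 | tert-butyl (2E,10E)-12-hydroxy-6,6,10-trimethyl-4-oxododeca-2,10-dienoate | OC/C=C(\C)CCCC(C)(C)CC(=O)/C=C/C(=O)OC(C)(C)C | intermediate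
13 | tert-butyl (2E,10E)-6,6,10-trimethyl-4-oxo-12-[(trimethylsilyl)oxy]dodeca-2,10-dienoate | C[Si](C)(C)OC/C=C(\C)CCCC(C)(C)CC(=O)/C=C/C(=O)OC(C)(C)C | intermediate (not isolated)
14 | tert-butyl (2E,4Z,10E)-6,6,10-trimethyl-4-[(triisopropylsilyl)oxy]-12-[(trimethylsilyl)oxy]dodeca-2,4,10-trienoate | C[Si](C)(C)OC/C=C(\C)CCCC(C)(C)/C=C(O[Si](C(C)C)(C(C)C)C(C)C)/C=C/C(=O)OC(C)(C)C | intermediate (not isolated)
15 | tert-butyl (2E,4Z,10E)-12-hydroxy-6,6,10-trimethyl-4-[(triisopropylsilyl)oxy]dodeca-2,4,10-trienoate | OC/C=C(\C)CCCC(C)(C)/C=C(O[Si](C(C)C)(C(C)C)C(C)C)/C=C/C(=O)OC(C)(C)C | intermediate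
16 | tert-butyl (2E,4Z,10E)-6,6,10-trimethyl-12-oxo-4-[(triisopropylsilyl)oxy]dodeca-2,4,10-trienoate (key-step precursor) | O=C/C=C(\C)CCCC(C)(C)/C=C(O[Si](C(C)C)(C(C)C)C(C)C)/C=C/C(=O)OC(C)(C)C | intermediate
17 | tert-butyl (1R,2R,4aR,8aR)-1-formyl-5,5,8a-trimethyl-4-[(triisopropylsilyl)oxy]-1,2,4a,5,6,7,8,8a-octahydronaphthalene-2-carboxylate (key-step product) | O=C[C@@H]1[C@H](C(=O)OC(C)(C)C)C=C(O[Si](C(C)C)(C(C)C)C(C)C)[C@@H]2C(C)(C)CCC[C@@]12C | intermediate
18 | tert-butyl (1R,2S,4aR,8aS)-1-ethenyl-5,5,8a-trimethyl-4-[(triisopropylsilyl)oxy]-1,2,4a,5,6,7,8,8a-octahydronaphthalene-2-carboxylate | C=C[C@@H]1[C@H](C(=O)OC(C)(C)C)C=C(O[Si](C(C)C)(C(C)C)C(C)C)[C@@H]2C(C)(C)CCC[C@@]12C | intermediate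
19 | tert-butyl (1R,2R,4aR,8aS)-1-ethenyl-5,5,8a-trimethyl-4-oxodecahydronaphthalene-2-carboxylate (ester axial, cis to C20) | C=C[C@@H]1[C@H](C(=O)OC(C)(C)C)CC(=O)[C@@H]2C(C)(C)CCC[C@@]12C | intermediate (not isolated)
20 | tert-butyl (1R,2S,4aR,8aS)-1-ethenyl-5,5,8a-trimethyl-4-oxodecahydronaphthalene-2-carboxylate (ester equatorial) | C=C[C@@H]1[C@@H](C(=O)OC(C)(C)C)CC(=O)[C@@H]2C(C)(C)CCC[C@@]12C | intermediate
21 | potassium C6=C7 enolate of 20 | C=C[C@@H]1[C@@H](C(=O)OC(C)(C)C)C=C([O-])[C@@H]2C(C)(C)CCC[C@@]12C.[K+] | intermediate (not isolated)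
22 | tert-butyl (1R,2R,4aR,8aS)-1-ethenyl-5,5,8a-trimethyl-4-{[(trifluoromethyl)sulfonyl]oxy}-1,2,4a,5,6,7,8,8a-octahydronaphthalene-2-carboxylate | C=C[C@@H]1[C@@H](C(=O)OC(C)(C)C)C=C(OS(=O)(=O)C(F)(F)F)[C@@H]2C(C)(C)CCC[C@@]12C | intermediate
23 | tert-butyl (1R,2S,4aR,8aS)-1-ethenyl-5,5,8a-trimethyl-1,2,4a,5,6,7,8,8a-octahydronaphthalene-2-carboxylate | C=C[C@@H]1[C@@H](C(=O)OC(C)(C)C)C=C[C@@H]2C(C)(C)CCC[C@@]12C | intermediate
24 | 2-(prop-2-yn-1-yloxy)tetrahydro-2H-pyran (racemic) | C#CCOC1CCCCO1 | starting material
25 | lithium 3-(tetrahydro-2H-pyran-2-yloxy)prop-1-yn-1-ide | [Li]C#CCOC1CCCCO1 | intermediate (not isolated)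
26 | tert-butyl 4-(tetrahydro-2H-pyran-2-yloxy)but-2-ynoate | CC(C)(C)OC(=O)C#CCOC1CCCCO1 | intermediate (not isolated)
27 | tert-butyl 4-hydroxybut-2-ynoate | OCC#CC(=O)OC(C)(C)C | intermediate
28 | tert-butyl (2Z)-4-hydroxy-3-iodobut-2-enoate | OC/C(I)=C/C(=O)OC(C)(C)C | intermediate
29 | tert-butyl (2Z)-4-acetoxy-3-iodobut-2-enoate | CC(=O)OC/C(I)=C/C(=O)OC(C)(C)C | intermediate
30 | tert-butyl (1R,2S,4aR,8aS)-1-[2-(9-borabicyclo[3.3.1]nonan-9-yl)ethyl]-5,5,8a-trimethyl-1,2,4a,5,6,7,8,8a-octahydronaphthalene-2-carboxylate | B1(CC[C@@H]2[C@@H](C(=O)OC(C)(C)C)C=C[C@@H]3C(C)(C)CCC[C@@]23C)C4CCCC1CCC4 | intermediate (not isolated)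
31 | tert-butyl (1R,2S,4aR,8aS)-1-[(3E)-3-(acetoxymethyl)-5-tert-butoxy-5-oxopent-3-en-1-yl]-5,5,8a-trimethyl-1,2,4a,5,6,7,8,8a-octahydronaphthalene-2-carboxylate | CC(=O)OC/C(=C/C(=O)OC(C)(C)C)CC[C@@H]1[C@@H](C(=O)OC(C)(C)C)C=C[C@@H]2C(C)(C)CCC[C@@]12C | intermediate
32 | (1R,2S,4aR,8aS)-1-[(3E)-3-(acetoxymethyl)-4-carboxybut-3-en-1-yl]-5,5,8a-trimethyl-1,2,4a,5,6,7,8,8a-octahydronaphthalene-2-carboxylic acid | CC(=O)OC/C(=C/C(=O)O)CC[C@@H]1[C@@H](C(=O)O)C=C[C@@H]2C(C)(C)CCC[C@@]12C | target

Total step count: 17.
Longest linear sequence: 14 (steps 1–12, 16 and 17); steps 13–15 form the side-chain branch.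

Steps most likely to fail

1. Step 8 (the step that carries the label). The hindered β,β-disubstituted enal may not be activated enough for C5–C10 bond formation at low temperature, the catalyst may discriminate the two faces of C10 poorly, or free acid may desilylate the diene before it reacts. The fallback uses known chemistry: trienal 16 is cyclised with stoichiometric Me2AlCl in CH2Cl2 (−78 to 0 °C), an established achiral promoter for silyloxydiene trienals. This should give the racemate, that is 17 together with its mirror image, the enantiomeric cycloadduct F1. The two are separated by preparative chromatography on a chiral stationary phase, and 17 re-enters the route at step 9; all later stereocentres still follow by equilibration.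

2. Step 6. The transient trimethylsilyl ether may be lost or exchanged for a triisopropylsilyl group under the silyl triflate, which would cap the primary oxygen irreversibly and block the oxidation to the enal. In the fallback, alcohol 12 is acetylated (Ac2O, pyridine) to the keto acetate F2. Soft enolisation (i-Pr3SiOTf, Et3N) then gives the acetate-protected dienol ether F3, and methanolysis of the primary allylic acetate with K2CO3 in MeOH at 0 °C returns alcohol 15.

3. Step 16. β-Acetoxy elimination from the alkenylpalladium intermediate (towards an allenoate) or hydrolysis of the acetate by the aqueous base may compete with transmetalation of the hindered alkylborane. In the fallback, the same borane 30, made from diene 23, is coupled under the same catalyst with the unprotected iodo alcohol 28, an intermediate of the main route. This should give the hydroxy diester F4, which is acetylated (Ac2O, pyridine, DMAP) to 31.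

Further compounds
F1 | step 8 | tert-butyl (1S,2S,4aS,8aS)-1-formyl-5,5,8a-trimethyl-4-[(triisopropylsilyl)oxy]-1,2,4a,5,6,7,8,8a-octahydronaphthalene-2-carboxylate (enantiomer of 17) | O=C[C@H]1[C@@H](C(=O)OC(C)(C)C)C=C(O[Si](C(C)C)(C(C)C)C(C)C)[C@H]2C(C)(C)CCC[C@]12C
F2 | step 6 | tert-butyl (2E,10E)-12-acetoxy-6,6,10-trimethyl-4-oxododeca-2,10-dienoate | CC(=O)OC/C=C(\C)CCCC(C)(C)CC(=O)/C=C/C(=O)OC(C)(C)C
F3 | step 6 | tert-butyl (2E,4Z,10E)-12-acetoxy-6,6,10-trimethyl-4-[(triisopropylsilyl)oxy]dodeca-2,4,10-trienoate | CC(=O)OC/C=C(\C)CCCC(C)(C)/C=C(O[Si](C(C)C)(C(C)C)C(C)C)/C=C/C(=O)OC(C)(C)C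
F4 | step 16 | tert-butyl (1R,2S,4aR,8aS)-1-[(3E)-5-tert-butoxy-3-(hydroxymethyl)-5-oxopent-3-en-1-yl]-5,5,8a-trimethyl-1,2,4a,5,6,7,8,8a-octahydronaphthalene-2-carboxylate | OC/C(=C/C(=O)OC(C)(C)C)CC[C@@H]1[C@@H](C(=O)OC(C)(C)C)C=C[C@@H]2C(C)(C)CCC[C@@]12C
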